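**Plan**
- Retrosynthesis, in order: the CH2OH on pyrrole C5 goes back to CHO; the C5–CHO bond is cut (formylation); the bond from pyrrole C2 to the ketone carbon C1 is cut (acylation by the fatty amide); last, the chain bond C11–C12 is cut into two carboxylic acids.
- Forward: the chain is joined first, a C12 half-ester and a C8 iso-acid giving the complete C18 iso-ester in one electrolysis. Then ester → dimethylamide → 2-acylpyrrole → 5-formyl → 5-hydroxymethyl.
- Enabling feature: C11 and C12 lie inside the unbroken run of fourteen methylenes (C2–C15), ten carbons from the ketone carbon C1 and the pyrrole ring and four from the isopropyl methine C16. Both are unactivated CH2 carbons of like polarity with no heteroatom, branch or ring nearby, so each can be generated as a primary alkyl radical from a carboxylic acid; the carboxyl groups are the only activating groups and leave as CO2 in the event itself.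
- The pyrrole ring is bought intact and no ring is formed; its two α-positions are substituted by two successive electrophilic substitutions.
- Stereochemistry: the target has no stereocentre and no stereogenic double bond, so nothing has to be controlled.

Key step: step 1

Remark on the chemistry: 6-methylheptanoic acid is taken as the single isomer, not the technical "isooctanoic acid" mixture.

**Step 1**
Reactants: 1 12-methoxy-12-oxododecanoic acid (monomethyl dodecanedioate); 2 6-methylheptanoic acid (3 equiv)
Product: 5 methyl 16-methylheptadecanoate, via 11-methoxy-11-oxoundecyl radical 3 (not isolated), via 5-methylhexyl radical 4 (not isolated)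
Conditions: NaOMe (ca. 0.1 equiv per acid, partial neutralisation), MeOH, smooth Pt anode/Pt cathode, undivided cell, constant current ca. 0.2 A cm⁻², 40–50 °C
Reagents that add atoms: none
Why: Crossed Kolbe electrolysis of a dicarboxylic half-ester with a monocarboxylic acid (Brown–Walker type): both carboxylates are oxidised at the platinum anode and lose CO2 to give the primary radicals 3 and 4, which combine in the anode layer to form the C11–C12 bond. The closest known reaction type is the classical crossed Kolbe synthesis of long-chain and iso-branched fatty esters from half-esters and alkanoic acids. No ring is closed and no stereocentre is formed. The selectivity needed is cross- over homo-coupling and radical coupling over further oxidation to carbocations (Hofer–Moest pathway); the excess of the cheaper acid 2 should channel radical 3 statistically into the cross product, and both radicals are primary, without α-branch or α-heteroatom, so at high current density in weakly acidic methanol they should couple and not be oxidised further. The methyl ester of 1 (matched to the solvent, so transesterification is invisible) and the isopropyl end of 2 are remote from the radical centres and inert at the anode, and the two homo-dimers (a C14 hydrocarbon and a C24 diester) differ enough from 5 in volatility and polarity to be removed by distillation or chromatography.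

**Step 2**
Reactants: 5 methyl 16-methylheptadecanoate
Product: 6 N,N,16-trimethylheptadecanamide
Conditions: Me2NH (2 M in THF), AlMe3 (2 M in toluene), toluene, 0 °C → 80 °C; aq. Rochelle salt
Reagents that add atoms: dimethylamine CNC
Why: Weinreb aminolysis of an ester: the aluminium amide formed from AlMe3 and Me2NH should convert the unactivated methyl ester directly into the tertiary amide, and the substrate has no other reactive group.

**Step 3**
Reactants: 6 N,N,16-trimethylheptadecanamide; 7 1H-pyrrole
Product: 10 16-methyl-1-(1H-pyrrol-2-yl)heptadecan-1-one, via chloroiminium dichlorophosphate 8 (not isolated), via ketiminium chloride 9 (not isolated)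
Conditions: POCl3, ClCH2CH2Cl, 0 °C → rt; then 7, reflux; then aq. NaOAc, reflux
Reagents that add atoms: water O
Why: Vilsmeier–Haack acylation: POCl3 turns the amide into chloroiminium salt 8, which should attack pyrrole at its more nucleophilic α-position to give iminium salt 9 (deactivated, so no second acylation), and buffered hydrolysis then releases the 2-acylpyrrole with its oxygen coming from water.

**Step 4**
Reactants: 10 16-methyl-1-(1H-pyrrol-2-yl)heptadecan-1-one
Product: 12 5-(16-methylheptadecanoyl)-1H-pyrrole-2-carbaldehyde, via formiminium chloride 11 (not isolated)
Conditions: POCl3, DMF (premixed, 0 °C), ClCH2CH2Cl, 0 °C → 60 °C; then aq. NaOAc, 80 °C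
Reagents that add atoms: N,N-dimethylformamide CN(C)C=O; water O
Why: Vilsmeier–Haack formylation: the chloromethyliminium ion is a weak electrophile that meets the uncomplexed 2-acylpyrrole, so the intrinsic α-preference of pyrrole should direct it mainly to the free C5, the C4-formyl isomer being the expected minor product to be removed by chromatography, and the ketone, a vinylogous amide, should enolise too slowly to be chloroformylated at this temperature.

**Step 5**
Reactants: 12 5-(16-methylheptadecanoyl)-1H-pyrrole-2-carbaldehyde
Product: 13 1-[5-(hydroxymethyl)-1H-pyrrol-2-yl]-16-methylheptadecan-1-one (target)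
Conditions: NaBH4 (0.5 equiv), THF–MeOH, 0 °C; sat. aq. NH4Cl
Reagents that add atoms: none
Why: Chemoselective borohydride reduction: the formyl group is far more electrophilic than the pyrrol-2-yl alkyl ketone (a vinylogous amide flanked by the chain), so a limited amount of hydride at 0 °C should reduce only the aldehyde, and the neutral work-up avoids acid-induced azafulvenium formation from the hydroxymethylpyrrole.

**Compound list**
1 | 12-methoxy-12-oxododecanoic acid (monomethyl dodecanedioate) | COC(=O)CCCCCCCCCCC(=O)O | starting material
2 | 6-methylheptanoic acid | CC(C)CCCCC(=O)O | starting material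
3 | 11-methoxy-11-oxoundecyl radical | COC(=O)CCCCCCCCC[CH2] | intermediate
4 | 5-methylhexyl radical | CC(C)CCC[CH2] | intermediate
5 | methyl 16-methylheptadecanoate | CC(C)CCCCCCCCCCCCCCC(=O)OC | intermediate
6 | N,N,16-trimethylheptadecanamide | CC(C)CCCCCCCCCCCCCCC(=O)N(C)C | intermediate
7 | 1H-pyrrole | c1cc[nH]c1 | starting material
8 | (1-chloro-16-methylheptadecylidene)dimethylammonium dichlorophosphate | CC(C)CCCCCCCCCCCCCCC(Cl)=[N+](C)C.[O-]P(=O)(Cl)Cl | intermediate
9 | dimethyl[16-methyl-1-(1H-pyrrol-2-yl)heptadecylidene]ammonium chloride | CC(C)CCCCCCCCCCCCCCC(=[N+](C)C)c1ccc[nH]1.[Cl-] | intermediate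
10 | 16-methyl-1-(1H-pyrrol-2-yl)heptadecan-1-one | CC(C)CCCCCCCCCCCCCCC(=O)c1ccc[nH]1 | intermediate
11 | dimethyl{[5-(16-methylheptadecanoyl)-1H-pyrrol-2-yl]methylidene}ammonium chloride | CC(C)CCCCCCCCCCCCCCC(=O)c1ccc(C=[N+](C)C)[nH]1.[Cl-] | intermediate
12 | 5-(16-methylheptadecanoyl)-1H-pyrrole-2-carbaldehyde | CC(C)CCCCCCCCCCCCCCC(=O)c1ccc(C=O)[nH]1 | intermediate
13 | 1-[5-(hydroxymethyl)-1H-pyrrol-2-yl]-16-methylheptadecan-1-one | CC(C)CCCCCCCCCCCCCCC(=O)c1ccc(CO)[nH]1 | target

**Step count and risks**
Total step count: 5. Longest linear sequence: 5 steps (1/2 → 5 → 6 → 10 → 12 → 13).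

Steps most likely to fail:

1. Step 4. The electrophile may attack C4 instead of C5, because the acyl group deactivates the α-position it is conjugated with, or it may chloroformylate the ketone α-CH2. Fallback: the C5 carbon is bought with the ring. Setting out from 6, Vilsmeier–Haack acylation (POCl3, ClCH2CH2Cl, reflux) of commercial 2-methyl-1H-pyrrole can only occur at its one free α-position. It should give, through dimethyl[16-methyl-1-(5-methyl-1H-pyrrol-2-yl)heptadecylidene]ammonium chloride F1 and buffered hydrolysis (aq. NaOAc), 16-methyl-1-(5-methyl-1H-pyrrol-2-yl)heptadecan-1-one F2. Oxidation of its α-methyl group by ceric ammonium nitrate (THF–AcOH–H2O, rt), a known reaction of α-methylpyrroles that carry a carbonyl group at the other α-position, should then give the aldehyde, and the route is rejoined at 12.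

2. Step 1. Each radical may couple with itself, the radicals may be over-oxidised to cations (Hofer–Moest products), or the anode may become passivated. Fallback: a chemoselective nickel-catalysed decarboxylative alkyl–alkyl coupling, in which only one partner is a radical precursor. Setting out from 1, esterification with N-hydroxyphthalimide (DIC, cat. DMAP, CH2Cl2) gives the redox-active ester 1-(1,3-dioxoisoindolin-2-yl) 12-methyl dodecanedioate F3. Commercial 1-bromo-5-methylhexane is converted with Mg (THF) into (5-methylhexyl)magnesium bromide F4 and with ZnCl2 (0.5 equiv) into bis(5-methylhexyl)zinc F5. F3 and F5 with NiCl2·glyme and 4,4'-di-tert-butyl-2,2'-bipyridine in THF–DMF at rt should give the same ester without a statistical mixture, and the route is rejoined at 5.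

3. Step 3. The enolisable chloroiminium salt may self-condense and the acidic medium may oligomerise pyrrole. Fallback: the acyl group is delivered to a pyrrolyl anion under basic conditions. Setting out from 5, saponification (NaOH, aq. EtOH; HCl) gives 16-methylheptadecanoic acid F6. Oxalyl chloride with cat. DMF (CH2Cl2) gives 16-methylheptadecanoyl chloride F7. This is added at 0 °C to pyrrol-1-ylmagnesium bromide F8 (from 7 and EtMgBr, Et2O–toluene), which is acylated mainly at C2 (Oddo reaction), and the route is rejoined at 10.

**Further compounds**
F1 | step 4 | dimethyl[16-methyl-1-(5-methyl-1H-pyrrol-2-yl)heptadecylidene]ammonium chloride | CC(C)CCCCCCCCCCCCCCC(=[N+](C)C)c1ccc(C)[nH]1.[Cl-]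
F2 | step 4 | 16-methyl-1-(5-methyl-1H-pyrrol-2-yl)heptadecan-1-one | CC(C)CCCCCCCCCCCCCCC(=O)c1ccc(C)[nH]1
F3 | step 1 | 1-(1,3-dioxoisoindolin-2-yl) 12-methyl dodecanedioate | COC(=O)CCCCCCCCCCC(=O)ON1C(=O)c2ccccc2C1=O
F4 | step 1 | (5-methylhexyl)magnesium bromide | CC(C)CCCC[Mg]Br
F5 | step 1 | bis(5-methylhexyl)zinc | CC(C)CCCC[Zn]CCCCC(C)C
F6 | step 3 | 16-methylheptadecanoic acid | CC(C)CCCCCCCCCCCCCCC(=O)O
F7 | step 3 | 16-methylheptadecanoyl chloride | CC(C)CCCCCCCCCCCCCCC(=O)Cl
F8 | step 3 | pyrrol-1-ylmagnesium bromide | Br[Mg]n1cccc1
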